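**Retrosynthetic overview**

1. The route rests on C6 of the 1,2-dioxane (ring O1–O2–C3–C4–C5–C6; C1 = CO2H, C2 = CHCH3). C6 bears O1, a methyl group and a chain whose C7 and C8 are plain CH2 groups, so in a precursor C7 can be an alkene carbon and C8 a carbinol that stores the chirality meant for C6.
2. End game: CO2H from a C1 silyl ether (desilylation, two oxidations); the C7–C8 single bond from the (E)-C7=C8 alkene of a diene by diimide.
3. The only ring is closed by forming O1–C6: palladium-catalysed syn-SN2′ attack of the C3 hydroperoxide on C6=C7 with loss of the (8S)-hydroxyl.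
4. C3–OOH comes from the (3R)-mesylate with inversion. C8–C9 and the (8S)-carbinol come from a (−)-MIB-catalysed addition of the C9–C19 alkenylzinc (from (E)-geranylacetone) to a C1–C8 enal that already carries the mesylate.
5. The enal comes from an Evans syn aldol (C2, C3) with pent-4-ynal, then carboalumination–hydroxymethylation of the alkyne (C6 methyl, 6E, C8) and MnO2.

Key step: step 11

Remark: (E)-geranylacetone and (−)-MIB are taken as purchasable single isomers, and a metal alkoxide or acetylide that is only protonated on aqueous work-up is counted as the product of its step.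

**Route**

Step 1
Reactants: 1 (4S)-4-benzyl-3-propanoyl-1,3-oxazolidin-2-one; 2 pent-4-ynal
Product: 5 (4S)-4-benzyl-3-[(2S,3R)-3-hydroxy-2-methylhept-6-ynoyl]-1,3-oxazolidin-2-one, via boron enolate 3 (not isolated), via boron aldolate 4 (not isolated)
Conditions: Bu2BOTf, iPr2NEt, CH2Cl2, 0 °C; 2, −78 to 0 °C; aq. NaH2PO4/Na2HPO4 (pH 7), MeOH, 30% H2O2, 0 °C
Reagents that add atoms: none
Why: Evans syn aldol reaction: the (Z)-boron enolate should add to the aldehyde through a closed chair transition state on the enolate face opposite the benzyl group of the auxiliary, which sets C2 (S) and C3 (R) together in the syn relationship.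

Step 2
Reactants: 5 (4S)-4-benzyl-3-[(2S,3R)-3-hydroxy-2-methylhept-6-ynoyl]-1,3-oxazolidin-2-one
Product: 6 (2R,3R)-2-methylhept-6-yne-1,3-diol
Conditions: LiBH4, MeOH (1 equiv), THF, 0 °C to rt
Reagents that add atoms: none
Why: Hydride reduction of the N-acyl oxazolidinone by LiBH4 should give the 1,3-diol without touching C2, C3 or the alkyne, and sets the auxiliary free for recovery.

Step 3
Reactants: 6 (2R,3R)-2-methylhept-6-yne-1,3-diol
Product: 7 (2R,3R)-1-[(tert-butyldiphenylsilyl)oxy]-2-methylhept-6-yn-3-ol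
Conditions: TBDPSCl, imidazole, CH2Cl2, 0 °C
Reagents that add atoms: tert-butyl(chloro)diphenylsilane, CC(C)(C)[Si](Cl)(c1ccccc1)c1ccccc1
Why: Silyl ether formation with the bulky chlorosilane should occur only at the primary C1 hydroxyl, the secondary C3 hydroxyl being flanked by the C2 branch.

Step 4
Reactants: 7 (2R,3R)-1-[(tert-butyldiphenylsilyl)oxy]-2-methylhept-6-yn-3-ol
Product: 10 (2E,6R,7R)-8-[(tert-butyldiphenylsilyl)oxy]-3,7-dimethyloct-2-ene-1,6-diol, via alkenylalane 8 (not isolated), via lithium alanate 9 (not isolated)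
Conditions: AlMe3, Cp2ZrCl2 (cat.), CH2Cl2, 0 °C to rt; volatiles removed; n-BuLi, THF/hexane, −78 °C; (CH2O)n, −78 °C to rt; aq. KNaC4H4O6
Reagents that add atoms: trimethylaluminium, C[Al](C)C; paraformaldehyde (as formaldehyde), C=O
Why: Negishi zirconium-catalysed carboalumination should add CH3 (to C6) and aluminium (to C7) syn across the terminal alkyne, and hydroxymethylation of the derived alanate with retention then gives the (6E)-trisubstituted alkene and C8 in one flask, the C3 hydroxyl being masked meanwhile as its aluminium alkoxide.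

Step 5
Reactants: 10 (2E,6R,7R)-8-[(tert-butyldiphenylsilyl)oxy]-3,7-dimethyloct-2-ene-1,6-diol
Product: 11 (2E,6R,7R)-8-[(tert-butyldiphenylsilyl)oxy]-6-hydroxy-3,7-dimethyloct-2-enal
Conditions: MnO2 (excess), CH2Cl2, rt
Reagents that add atoms: none
Why: MnO2 oxidises allylic alcohols chemoselectively, so only the C8 hydroxyl should be converted into the (E)-enal, and the neutral medium should keep the free C3 hydroxyl from adding to the enal.

Step 6
Reactants: 11 (2E,6R,7R)-8-[(tert-butyldiphenylsilyl)oxy]-6-hydroxy-3,7-dimethyloct-2-enal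
Product: 12 (2R,3R,6E)-1-[(tert-butyldiphenylsilyl)oxy]-2,6-dimethyl-8-oxooct-6-en-3-yl methanesulfonate
Conditions: MsCl, Et3N, CH2Cl2, −20 °C
Reagents that add atoms: methanesulfonyl chloride, CS(=O)(=O)Cl
Why: Sulfonylation of the secondary alcohol (retention at C3) is placed here because the later, acid-labile C8 carbinol could neither be told apart from C3–OH nor survive mesylation, and the cold amine conditions should leave the enal untouched.

Step 7
Reactants: 13 (5E)-6,10-dimethylundeca-5,9-dien-2-one ((E)-geranylacetone)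
Product: 16 (5E)-6,10-dimethylundeca-5,9-dien-1-yne, via lithium enolate 14 (not isolated), via enol phosphate 15 (not isolated)
Conditions: LiN(iPr)2, THF, −78 °C; ClP(O)(OEt)2, −78 °C to rt; LiN(iPr)2 (2.3 equiv), THF, −78 °C to rt; aq. NH4Cl
Reagents that add atoms: none
Why: Conversion of a methyl ketone into a terminal alkyne by kinetic enolisation at the methyl group, O-phosphorylation and base-induced elimination of the enol phosphate, to which the trisubstituted alkenes are inert.

Step 8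
Reactants: 16 (5E)-6,10-dimethylundeca-5,9-dien-1-yne
Product: 18 (1E,5E)-1-iodo-2,6,10-trimethylundeca-1,5,9-triene, via alkenylalane 17 (not isolated)
Conditions: AlMe3, Cp2ZrCl2 (cat.), CH2Cl2, rt; I2, THF, −30 to 0 °C
Reagents that add atoms: trimethylaluminium, C[Al](C)C; iodine, II
Why: Negishi carboalumination (syn, methyl to the internal carbon) followed by iodinolysis of the C–Al bond with retention should give the (1E)-iodide only.

Step 9
Reactants: 18 (1E,5E)-1-iodo-2,6,10-trimethylundeca-1,5,9-triene; 12 (2R,3R,6E)-1-[(tert-butyldiphenylsilyl)oxy]-2,6-dimethyl-8-oxooct-6-en-3-yl methanesulfonate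
Product: 21 (2R,3R,6E,8S,9E,13E)-1-[(tert-butyldiphenylsilyl)oxy]-8-hydroxy-2,6,10,14,18-pentamethylnonadeca-6,9,13,17-tetraen-3-yl methanesulfonate, via alkenyllithium 19 (not isolated), via dialkenylzinc 20 (not isolated)
Conditions: 18 (2.4 equiv), t-BuLi (4.8 equiv), Et2O, −78 °C; ZnBr2 (1.2 equiv), −78 to 0 °C; N,N,N′,N′-tetraethylethane-1,2-diamine, (−)-MIB (10 mol %), toluene/hexane; 12, 0 °C; aq. NH4Cl
Reagents that add atoms: none
Why: Amino-alcohol-catalysed enantioselective addition of an alkenylzinc to an aldehyde: the zinc aminoalkoxide of (−)-MIB should deliver the alkenyl group to the Si face of the enal, which sets C8 as (S) by catalyst control, and because the hydrocarbon partner carries the organometallic the mesylate only meets an organozinc, which does not attack sulfonates.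

Step 10
Reactants: 21 (2R,3R,6E,8S,9E,13E)-1-[(tert-butyldiphenylsilyl)oxy]-8-hydroxy-2,6,10,14,18-pentamethylnonadeca-6,9,13,17-tetraen-3-yl methanesulfonate
Product: 22 (2R,3S,6E,8S,9E,13E)-1-[(tert-butyldiphenylsilyl)oxy]-3-hydroperoxy-2,6,10,14,18-pentamethylnonadeca-6,9,13,17-tetraen-8-ol
Conditions: 50% aq. H2O2 (large excess), KOH, MeOH/THF, 0 °C to rt; chromatography on Et3N-deactivated silica
Reagents that add atoms: hydrogen peroxide, OO
Why: SN2 displacement of the secondary mesylate by hydroperoxide anion should invert C3 from (R) to the (S)-hydroperoxide; the alkaline medium is harmless to the bis-allylic carbinol and the electron-rich alkenes, and the enal that such conditions would epoxidise is already consumed.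

Step 11
Reactants: 22 (2R,3S,6E,8S,9E,13E)-1-[(tert-butyldiphenylsilyl)oxy]-3-hydroperoxy-2,6,10,14,18-pentamethylnonadeca-6,9,13,17-tetraen-8-ol
Product: 23 tert-butyl{(2R)-2-[(3S,6R)-6-methyl-6-[(1E,3E,7E)-4,8,12-trimethyltrideca-1,3,7,11-tetraen-1-yl]-1,2-dioxan-3-yl]propoxy}diphenylsilane
Conditions: PdCl2(MeCN)2 (10 mol %), THF, 0 °C
Reagents that add atoms: none
Why: Proposed new method: the divalent palladium of PdCl2(MeCN)2 should bind the C6=C7 alkene on the face of the C8 hydroxyl in the conformer whose C8–H eclipses the alkene (the one free of 1,3-allylic strain with the C6 methyl), take up the C3 hydroperoxide as a peroxide ligand, deliver O1 to C6 on that same face and then lose palladium and the C8 hydroxide syn, which returns the divalent catalyst, sets free water and leaves the (E)-C7=C8 alkene. The closest known reaction types are the PdCl2(MeCN)2-catalysed syn-SN2′ cyclisation of hydroxy allylic alcohols to 2-alkenyl tetrahydropyrans with 1,3-chirality transfer and the Pd(OAc)2-catalysed peroxypalladation of unsaturated hydroperoxides to 1,2-dioxanes; new are the hydroperoxide as nucleophile in the chirality-transferring variant and the fully substituted terminus. The 1,2-dioxane (O1, O2, C3, C4, C5, C6) closes in a 6-exo-trig mode. The new stereocentre C6 is controlled by the (8S)-carbinol: with the (6E)-alkene, entry of O1 syn to the departing hydroxyl gives (6R) in the diene, which is the arrangement that reads (6S) in the target once C7 is saturated, and the remote C3 centre has no say. The step needs attack at C6 only and on one face: attack at C8 or C10 would require an eight- or ten-membered peroxide ring, C6 is the more substituted and electronically preferred alkene carbon, and the face is fixed by hydroxyl-directed coordination on the strain-minimised (E)-alkene. Palladium stays divalent, so the O–O bond should not be reduced, and the cold neutral conditions are chosen to outrun ionisation of the bis-allylic carbinol.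

Step 12
Reactants: 23 tert-butyl{(2R)-2-[(3S,6R)-6-methyl-6-[(1E,3E,7E)-4,8,12-trimethyltrideca-1,3,7,11-tetraen-1-yl]-1,2-dioxan-3-yl]propoxy}diphenylsilane
Product: 24 tert-butyl{(2R)-2-[(3S,6S)-6-methyl-6-[(3E,7E)-4,8,12-trimethyltrideca-3,7,11-trien-1-yl]-1,2-dioxan-3-yl]propoxy}diphenylsilane
Conditions: 2-O2NC6H4SO2NHNH2, Et3N, CH2Cl2, rt (portionwise, monitored)
Reagents that add atoms: none
Why: Diimide reduction (concerted syn transfer of two hydrogens) is much faster for the 1,2-disubstituted C7=C8 alkene than for the three trisubstituted ones and does not reduce O–O bonds, so only the descriptor of C6 changes, not its geometry.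

Step 13
Reactants: 24 tert-butyl{(2R)-2-[(3S,6S)-6-methyl-6-[(3E,7E)-4,8,12-trimethyltrideca-3,7,11-trien-1-yl]-1,2-dioxan-3-yl]propoxy}diphenylsilane
Product: 25 (2R)-2-[(3S,6S)-6-methyl-6-[(3E,7E)-4,8,12-trimethyltrideca-3,7,11-trien-1-yl]-1,2-dioxan-3-yl]propan-1-ol
Conditions: Bu4NF, AcOH (1:1), THF, 0 °C to rt
Reagents that add atoms: none
Why: Fluoride-induced cleavage of the silyl ether, buffered with acetic acid so that the hydrogen at C3 next to the peroxide is not exposed to a strong base (Kornblum–DeLaMare fragmentation).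

Step 14
Reactants: 25 (2R)-2-[(3S,6S)-6-methyl-6-[(3E,7E)-4,8,12-trimethyltrideca-3,7,11-trien-1-yl]-1,2-dioxan-3-yl]propan-1-ol
Product: 26 (2S)-2-[(3S,6S)-6-methyl-6-[(3E,7E)-4,8,12-trimethyltrideca-3,7,11-trien-1-yl]-1,2-dioxan-3-yl]propanal
Conditions: Dess–Martin periodinane, NaHCO3, CH2Cl2, 0 °C; used at once
Reagents that add atoms: none
Why: Dess–Martin oxidation under buffered, non-basic conditions should give the aldehyde without epimerising C2 or causing β-elimination of the C3 peroxy oxygen.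

Step 15
Reactants: 26 (2S)-2-[(3S,6S)-6-methyl-6-[(3E,7E)-4,8,12-trimethyltrideca-3,7,11-trien-1-yl]-1,2-dioxan-3-yl]propanal
Product: 27 (2S)-2-[(3S,6S)-6-methyl-6-[(3E,7E)-4,8,12-trimethyltrideca-3,7,11-trien-1-yl]-1,2-dioxan-3-yl]propanoic acid (target)
Conditions: NaClO2, NaH2PO4, 2-methylbut-2-ene (large excess), t-BuOH/H2O, 0 °C
Reagents that add atoms: sodium chlorite, [Na+].[O-]Cl=O
Why: Pinnick oxidation in a weakly acidic buffer converts the aldehyde into the acid, the excess 2-methylbut-2-ene trapping the hypochlorous acid that would otherwise attack the trisubstituted alkenes.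

**Compound list**

1 | (4S)-4-benzyl-3-propanoyl-1,3-oxazolidin-2-one | CCC(=O)N1[C@@H](Cc2ccccc2)COC1=O | starting material
2 | pent-4-ynal | C#CCCC=O | starting material
3 | (4S)-4-benzyl-3-{(1Z)-1-[(dibutylboranyl)oxy]prop-1-en-1-yl}-1,3-oxazolidin-2-one (boron enolate) | C/C=C(\OB(CCCC)CCCC)N1[C@@H](Cc2ccccc2)COC1=O | intermediate
4 | (4S)-4-benzyl-3-{(2S,3R)-3-[(dibutylboranyl)oxy]-2-methylhept-6-ynoyl}-1,3-oxazolidin-2-one (boron aldolate) | C#CCC[C@H]([C@H](C)C(=O)N1[C@@H](Cc2ccccc2)COC1=O)OB(CCCC)CCCC | intermediate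
5 | (4S)-4-benzyl-3-[(2S,3R)-3-hydroxy-2-methylhept-6-ynoyl]-1,3-oxazolidin-2-one | C#CCC[C@H]([C@H](C)C(=O)N1[C@@H](Cc2ccccc2)COC1=O)O | intermediate
6 | (2R,3R)-2-methylhept-6-yne-1,3-diol | C#CCC[C@H]([C@H](C)CO)O | intermediate
7 | (2R,3R)-1-[(tert-butyldiphenylsilyl)oxy]-2-methylhept-6-yn-3-ol | C#CCC[C@H]([C@H](C)CO[Si](c1ccccc1)(c1ccccc1)C(C)(C)C)O | intermediate
8 | alkenylalane: (E)-C7 dimethylalanyl, C6 methyl alkene derived from 7, C3 oxygen as dimethylaluminium alkoxide | C[Al](C)/C=C(C)/CC[C@H]([C@H](C)CO[Si](c1ccccc1)(c1ccccc1)C(C)(C)C)O[Al](C)C | intermediate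
9 | lithium butyl(dimethyl)alkenylalanate derived from 8 | [Li+].CCCC[Al-](C)(C)/C=C(C)/CC[C@H]([C@H](C)CO[Si](c1ccccc1)(c1ccccc1)C(C)(C)C)O[Al](C)C | intermediate
10 | (2E,6R,7R)-8-[(tert-butyldiphenylsilyl)oxy]-3,7-dimethyloct-2-ene-1,6-diol | OC/C=C(C)/CC[C@H]([C@H](C)CO[Si](c1ccccc1)(c1ccccc1)C(C)(C)C)O | intermediate
11 | (2E,6R,7R)-8-[(tert-butyldiphenylsilyl)oxy]-6-hydroxy-3,7-dimethyloct-2-enal | O=C/C=C(C)/CC[C@H]([C@H](C)CO[Si](c1ccccc1)(c1ccccc1)C(C)(C)C)O | intermediate
12 | (2R,3R,6E)-1-[(tert-butyldiphenylsilyl)oxy]-2,6-dimethyl-8-oxooct-6-en-3-yl methanesulfonate | O=C/C=C(C)/CC[C@H]([C@H](C)CO[Si](c1ccccc1)(c1ccccc1)C(C)(C)C)OS(C)(=O)=O | intermediate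
13 | (5E)-6,10-dimethylundeca-5,9-dien-2-one ((E)-geranylacetone) | CC(=O)CC/C=C(\C)CCC=C(C)C | starting material
14 | lithium (5E)-6,10-dimethylundeca-1,5,9-trien-2-olate (kinetic enolate) | C=C(O[Li])CC/C=C(\C)CCC=C(C)C | intermediate
15 | diethyl (5E)-6,10-dimethylundeca-1,5,9-trien-2-yl phosphate | C=C(CC/C=C(\C)CCC=C(C)C)OP(=O)(OCC)OCC | intermediate
16 | (5E)-6,10-dimethylundeca-5,9-dien-1-yne | C#CCC/C=C(\C)CCC=C(C)C | intermediate
17 | dimethyl[(1E,5E)-2,6,10-trimethylundeca-1,5,9-trien-1-yl]alane | C[Al](C)/C=C(C)/CC/C=C(\C)CCC=C(C)C | intermediate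
18 | (1E,5E)-1-iodo-2,6,10-trimethylundeca-1,5,9-triene | I/C=C(C)/CC/C=C(\C)CCC=C(C)C | intermediate
19 | [(1E,5E)-2,6,10-trimethylundeca-1,5,9-trien-1-yl]lithium | [Li]/C=C(C)/CC/C=C(\C)CCC=C(C)C | intermediate
20 | bis[(1E,5E)-2,6,10-trimethylundeca-1,5,9-trien-1-yl]zinc | CC(C)=CCC/C(C)=C/CC/C(C)=C/[Zn]/C=C(C)/CC/C=C(\C)CCC=C(C)C | intermediate
21 | (2R,3R,6E,8S,9E,13E)-1-[(tert-butyldiphenylsilyl)oxy]-8-hydroxy-2,6,10,14,18-pentamethylnonadeca-6,9,13,17-tetraen-3-yl methanesulfonate | CC(C)=CCC/C(C)=C/CC/C(C)=C/[C@H](O)/C=C(C)/CC[C@H]([C@H](C)CO[Si](c1ccccc1)(c1ccccc1)C(C)(C)C)OS(C)(=O)=O | intermediate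
22 | (2R,3S,6E,8S,9E,13E)-1-[(tert-butyldiphenylsilyl)oxy]-3-hydroperoxy-2,6,10,14,18-pentamethylnonadeca-6,9,13,17-tetraen-8-ol | CC(C)=CCC/C(C)=C/CC/C(C)=C/[C@H](O)/C=C(C)/CC[C@@H]([C@H](C)CO[Si](c1ccccc1)(c1ccccc1)C(C)(C)C)OO | intermediate
23 | tert-butyl{(2R)-2-[(3S,6R)-6-methyl-6-[(1E,3E,7E)-4,8,12-trimethyltrideca-1,3,7,11-tetraen-1-yl]-1,2-dioxan-3-yl]propoxy}diphenylsilane | CC(C)=CCC/C(C)=C/CC/C(C)=C/C=C/[C@@]1(C)CC[C@@H]([C@H](C)CO[Si](c2ccccc2)(c2ccccc2)C(C)(C)C)OO1 | intermediate
24 | tert-butyl{(2R)-2-[(3S,6S)-6-methyl-6-[(3E,7E)-4,8,12-trimethyltrideca-3,7,11-trien-1-yl]-1,2-dioxan-3-yl]propoxy}diphenylsilane | CC(C)=CCC/C(C)=C/CC/C(C)=C/CC[C@@]1(C)CC[C@@H]([C@H](C)CO[Si](c2ccccc2)(c2ccccc2)C(C)(C)C)OO1 | intermediate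
25 | (2R)-2-[(3S,6S)-6-methyl-6-[(3E,7E)-4,8,12-trimethyltrideca-3,7,11-trien-1-yl]-1,2-dioxan-3-yl]propan-1-ol | CC(C)=CCC/C(C)=C/CC/C(C)=C/CC[C@@]1(C)CC[C@@H]([C@H](C)CO)OO1 | intermediate
26 | (2S)-2-[(3S,6S)-6-methyl-6-[(3E,7E)-4,8,12-trimethyltrideca-3,7,11-trien-1-yl]-1,2-dioxan-3-yl]propanal | CC(C)=CCC/C(C)=C/CC/C(C)=C/CC[C@@]1(C)CC[C@@H]([C@H](C)C=O)OO1 | intermediate
27 | (2S)-2-[(3S,6S)-6-methyl-6-[(3E,7E)-4,8,12-trimethyltrideca-3,7,11-trien-1-yl]-1,2-dioxan-3-yl]propanoic acid | CC(C)=CCC/C(C)=C/CC/C(C)=C/CC[C@@]1(C)CC[C@@H]([C@H](C)C(=O)O)OO1 | target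

**Step count and risks**

Total steps: 15 (six for the C1–C8 enal, two for the C9–C19 iodide, seven from the union onward). Longest linear sequence: 13 (steps 1–6 and 9–15).

Steps most likely to fail:

1. Step 11 (the proposed new method). The bis-allylic carbinol may ionise to a pentadienyl cation faster than peroxypalladation, giving hydroxyl transposition, dehydration and loss of the chirality transfer. A palladium alkylperoxide may also oxidise the alkenes, or the transfer may run anti (which the antipodal ligand in step 9 would correct).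
   Fallback with known chemistry, setting out from 10 (with 20, made from 18 as in step 9) and returning at 24:
   - Diol 10 with MsCl/Et3N, then LiCl in DMF, should give (2R,3R,6E)-1-[(tert-butyldiphenylsilyl)oxy]-8-chloro-2,6-dimethyloct-6-en-3-yl methanesulfonate F1.
   - Negishi coupling of the allylic chloride with 20 under Pd(PPh3)4 (zerovalent palladium) in THF should give the skipped-diene mesylate (2R,3R,6E,9E,13E)-1-[(tert-butyldiphenylsilyl)oxy]-2,6,10,14,18-pentamethylnonadeca-6,9,13,17-tetraen-3-yl methanesulfonate F2.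
   - H2O2/KOH as in step 10 should give tert-butyl{[(2R,3S,6E,9E,13E)-3-hydroperoxy-2,6,10,14,18-pentamethylnonadeca-6,9,13,17-tetraen-1-yl]oxy}diphenylsilane F3.
   - Hg(OAc)2 (divalent mercury) in CH2Cl2 at 0 °C should close the dioxane by 6-exo peroxymercuration to the C7 acetoxymercurio dioxane F4.
   - Alkaline NaBH4 then replaces mercury by hydrogen to give 24 together with its C6 epimer, the (3S,6R)-dioxane F5, from which it is separated by chromatography.
   - C6 is not controlled on this path, and step 12 is not needed.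

2. Step 10. Elimination of the β-branched secondary mesylate may outrun the slow substitution, and hydroperoxide anion may attack the silyl ether.
   Fallback setting out from 21 and returning at 22:
   - 2-Methoxypropan-2-yl hydroperoxide F6 (from ozonolysis of 2,3-dimethylbut-2-ene in methanol) is alkylated by 21 with CsOH in DMF at 0 °C, a non-aqueous and more nucleophilic protected peroxide.
   - This should give, with inversion, the peroxyketal (2R,3S,6E,8S,9E,13E)-1-[(tert-butyldiphenylsilyl)oxy]-3-[(2-methoxypropan-2-yl)peroxy]-2,6,10,14,18-pentamethylnonadeca-6,9,13,17-tetraen-8-ol F7.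
   - The peroxyketal is unmasked to 22 with AcOH/THF/H2O at 0 °C, kept as brief as possible because of the acid-labile carbinol.

3. Step 9. An uncatalysed, lithium-halide-promoted addition may erode the enantioselectivity, and transfer of the 2,2-disubstituted alkenyl group may be sluggish.
   Fallback with reversed polarity, setting out from 7 and returning at 21:
   - Carboalumination of 7 as in step 4 to alkenylalane 8, then I2, should give (2R,3R,6E)-1-[(tert-butyldiphenylsilyl)oxy]-7-iodo-2,6-dimethylhept-6-en-3-ol F8.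
   - MsCl/Et3N should give (2R,3R,6E)-1-[(tert-butyldiphenylsilyl)oxy]-7-iodo-2,6-dimethylhept-6-en-3-yl methanesulfonate F9.
   - An asymmetric Nozaki–Hiyama–Kishi coupling with commercial (2E,6E)-farnesal gives 21. Conditions: CrCl2 (divalent chromium), NiCl2 (cat.), a chiral oxazoline–sulfonamide ligand chosen for Re-face delivery, Et3N, THF/MeCN. The mesylate is inert to the alkenylchromium species.

**Further compounds**

F1 | step 11 | (2R,3R,6E)-1-[(tert-butyldiphenylsilyl)oxy]-8-chloro-2,6-dimethyloct-6-en-3-yl methanesulfonate | ClC/C=C(C)/CC[C@H]([C@H](C)CO[Si](c1ccccc1)(c1ccccc1)C(C)(C)C)OS(C)(=O)=O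
F2 | step 11 | (2R,3R,6E,9E,13E)-1-[(tert-butyldiphenylsilyl)oxy]-2,6,10,14,18-pentamethylnonadeca-6,9,13,17-tetraen-3-yl methanesulfonate | CC(C)=CCC/C(C)=C/CC/C(C)=C/C/C=C(C)/CC[C@H]([C@H](C)CO[Si](c1ccccc1)(c1ccccc1)C(C)(C)C)OS(C)(=O)=O
F3 | step 11 | tert-butyl{[(2R,3S,6E,9E,13E)-3-hydroperoxy-2,6,10,14,18-pentamethylnonadeca-6,9,13,17-tetraen-1-yl]oxy}diphenylsilane | CC(C)=CCC/C(C)=C/CC/C(C)=C/C/C=C(C)/CC[C@@H]([C@H](C)CO[Si](c1ccccc1)(c1ccccc1)C(C)(C)C)OO
F4 | step 11 | C7 acetoxymercurio dioxane (24 bearing HgOAc at C7, both C6 epimers) | CC(C)=CCC/C(C)=C/CC/C(C)=C/CC([Hg]OC(C)=O)C1(C)CC[C@@H]([C@H](C)CO[Si](c2ccccc2)(c2ccccc2)C(C)(C)C)OO1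
F5 | step 11 | tert-butyl{(2R)-2-[(3S,6R)-6-methyl-6-[(3E,7E)-4,8,12-trimethyltrideca-3,7,11-trien-1-yl]-1,2-dioxan-3-yl]propoxy}diphenylsilane (C6 epimer of 24) | CC(C)=CCC/C(C)=C/CC/C(C)=C/CC[C@]1(C)CC[C@@H]([C@H](C)CO[Si](c2ccccc2)(c2ccccc2)C(C)(C)C)OO1
F6 | step 10 | 2-methoxypropan-2-yl hydroperoxide | COC(C)(C)OO
F7 | step 10 | (2R,3S,6E,8S,9E,13E)-1-[(tert-butyldiphenylsilyl)oxy]-3-[(2-methoxypropan-2-yl)peroxy]-2,6,10,14,18-pentamethylnonadeca-6,9,13,17-tetraen-8-ol | CC(C)=CCC/C(C)=C/CC/C(C)=C/[C@H](O)/C=C(C)/CC[C@@H]([C@H](C)CO[Si](c1ccccc1)(c1ccccc1)C(C)(C)C)OOC(C)(C)OC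
F8 | step 9 | (2R,3R,6E)-1-[(tert-butyldiphenylsilyl)oxy]-7-iodo-2,6-dimethylhept-6-en-3-ol | I/C=C(C)/CC[C@H]([C@H](C)CO[Si](c1ccccc1)(c1ccccc1)C(C)(C)C)O
F9 | step 9 | (2R,3R,6E)-1-[(tert-butyldiphenylsilyl)oxy]-7-iodo-2,6-dimethylhept-6-en-3-yl methanesulfonate | I/C=C(C)/CC[C@H]([C@H](C)CO[Si](c1ccccc1)(c1ccccc1)C(C)(C)C)OS(C)(=O)=O
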